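**Retrosynthetic overview**
1. Target 22 comes from tetra-MOM flavanone 21 by acetal cleavage. C2 is the only stereocentre.
2. Ring C (O1–C2–C3–C4–C4a–C8a) is not closed as a six-membered ring. The C2–C1′ bond is cut and, in the same operation, C4 is shifted from C3 back to C2. This leads to aryl iodide 17 (ring B) and benzofuran-3(2H)-one 13, whose side chain CH2–CO2N(phthaloyl) carries the future C3.
3. Enabling feature: C4=O stands 1,3 to C2 across an unsubstituted C3H2, and O1 sits on C2. A C3 radical hanging on the five-membered ring can therefore attack C4=O. The acyl shift is driven by formation of the O1-stabilised C2 radical, which a chiral aryl–nickel complex converts into the C2–aryl bond.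
4. The five-membered O-ring comes from salicylaldehyde 8 and methyl propiolate 9 by oxa-Michael addition and a Stetter reaction. The ester carbon activates this closure and later leaves as CO2.
5. The geranyl group lies para to O1, so phenol 7 is symmetric and its two ortho carbons are equivalent, which fixes the 6-geranyl pattern. Ring order: ring A (bought), then the five-membered O-ring (step 7), then ring C by expansion with ring B attached (step 13).

Key step: step 13

Assumption: the sense of induction of the nickel/BiOX catalyst on radical 20 cannot be derived from precedent, so the ligand enantiomer that proves to favour (2S) is taken.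

Step 1
Reactants: 1 phloroglucinol (benzene-1,3,5-triol)
Product: 2 3,5-bis(methoxymethoxy)phenol
Conditions: MOMCl (2 equiv), i-Pr2NEt, THF, 0 °C to rt; chromatography
Reagents that add atoms: chloromethyl methyl ether (MOMCl), COCCl
Why: Williamson-type O-alkylation of two of three equivalent phenols stops statistically at the bis-ether with two equivalents of reagent, and mono-, bis- and tris-ethers differ enough in polarity to be separated.

Step 2
Reactants: 2 3,5-bis(methoxymethoxy)phenol
Product: 3 [3,5-bis(methoxymethoxy)phenoxy]triisopropylsilane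
Conditions: TIPSCl, imidazole, DMF, rt
Reagents that add atoms: chlorotriisopropylsilane (TIPSCl), CC(C)[Si](Cl)(C(C)C)C(C)C
Why: Imidazole-promoted silyl ether formation masks the future O1 with a bulky group that neither directs lithiation nor is attacked by n-BuLi.

Step 3
Reactants: 3 [3,5-bis(methoxymethoxy)phenoxy]triisopropylsilane; 4 geranyl bromide [(2E)-1-bromo-3,7-dimethylocta-2,6-diene]
Product: 6 [4-geranyl-3,5-bis(methoxymethoxy)phenoxy]triisopropylsilane (geranyl = (2E)-3,7-dimethylocta-2,6-dien-1-yl), via aryllithium 5 (not isolated)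
Conditions: n-BuLi, THF, 0 °C; CuBr·SMe2 (10 mol %), 4, −78 °C to rt
Reagents that add atoms: none
Why: Directed ortho-metalation, in which the two MOM ethers cooperatively guide n-BuLi to the carbon between them (para to OTIPS), followed by copper-catalysed SN2 allylation with the primary allylic bromide, should keep the E-alkene and place the geranyl group on the symmetry axis of ring A.

Step 4
Reactants: 6 [4-geranyl-3,5-bis(methoxymethoxy)phenoxy]triisopropylsilane
Product: 7 4-geranyl-3,5-bis(methoxymethoxy)phenol
Conditions: n-Bu4NF, THF, 0 °C; aq NH4Cl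
Reagents that add atoms: none
Why: Fluoride-induced Si–O cleavage frees only the phenol that becomes O1, since MOM acetals and alkenes are inert to fluoride.

Step 5
Reactants: 7 4-geranyl-3,5-bis(methoxymethoxy)phenol
Product: 8 3-geranyl-6-hydroxy-2,4-bis(methoxymethoxy)benzaldehyde
Conditions: MgCl2, Et3N, (CH2O)n, MeCN, reflux; cold dilute HCl
Reagents that add atoms: paraformaldehyde (as formaldehyde), C=O
Why: Casnati–Skattebøl ortho-formylation through the magnesium phenoxide delivers formaldehyde only ortho to the free OH, and because both ortho carbons are equivalent by symmetry a single aldehyde with the substitution pattern of ring A should form.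

Step 6
Reactants: 8 3-geranyl-6-hydroxy-2,4-bis(methoxymethoxy)benzaldehyde; 9 methyl propiolate
Product: 10 methyl (E)-3-[2-formyl-4-geranyl-3,5-bis(methoxymethoxy)phenoxy]prop-2-enoate
Conditions: N-methylmorpholine (20 mol %), CH2Cl2, rt
Reagents that add atoms: none
Why: Amine-catalysed oxa-Michael addition of the phenol to the propiolate gives the E-β-aryloxyacrylate, which brings in C2 and C3 of the target together with a removable ester carbon.

Step 7
Reactants: 10 methyl (E)-3-[2-formyl-4-geranyl-3,5-bis(methoxymethoxy)phenoxy]prop-2-enoate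
Product: 11 methyl 2-[5-geranyl-4,6-bis(methoxymethoxy)-3-oxo-2,3-dihydro-1-benzofuran-2-yl]acetate (racemic)
Conditions: 3-benzyl-5-(2-hydroxyethyl)-4-methylthiazolium chloride (20 mol %), Et3N (40 mol %), DMF, 60 °C
Reagents that add atoms: none
Why: Intramolecular Stetter reaction, in which the carbene-derived acyl anion equivalent of the aldehyde adds 5-exo-trig to the oxygen-bearing β-carbon of the acrylate, is well known for salicylaldehyde-derived aryloxyacrylates; the new C2 centre is racemic and is erased in step 13.

Step 8
Reactants: 11 methyl 2-[5-geranyl-4,6-bis(methoxymethoxy)-3-oxo-2,3-dihydro-1-benzofuran-2-yl]acetate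
Product: 12 2-[5-geranyl-4,6-bis(methoxymethoxy)-3-oxo-2,3-dihydro-1-benzofuran-2-yl]acetic acid (racemic)
Conditions: LiOH·H2O, THF–H2O, 0 °C, argon; cold 1 M HCl to pH 3–4
Reagents that add atoms: lithium hydroxide (hydroxide oxygen ends in the acid), [Li+].[OH-]
Why: Saponification of the unhindered methyl ester, in which the acidic C2–H is deprotonated first and so shields the β-aryloxy ester from E1cB ring opening, with air excluded to avoid enolate oxidation.

Step 9
Reactants: 12 2-[5-geranyl-4,6-bis(methoxymethoxy)-3-oxo-2,3-dihydro-1-benzofuran-2-yl]acetic acid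
Product: 13 1,3-dioxoisoindolin-2-yl 2-[5-geranyl-4,6-bis(methoxymethoxy)-3-oxo-2,3-dihydro-1-benzofuran-2-yl]acetate (racemic redox-active ester)
Conditions: N-hydroxyphthalimide, DIC, CH2Cl2, 0 °C to rt (no amine base)
Reagents that add atoms: N-hydroxyphthalimide, O=C1c2ccccc2C(=O)N1O
Why: Carbodiimide esterification (Steglich type, run without amine base) gives the redox-active ester, and the absence of base keeps enolisation and E1cB opening slow.

Step 10
Reactants: 14 o-vanillin (2-hydroxy-3-methoxybenzaldehyde)
Product: 15 2-hydroxy-5-iodo-3-methoxybenzaldehyde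
Conditions: NIS, CF3CO2H (10 mol %), MeCN, rt
Reagents that add atoms: N-iodosuccinimide, O=C1CCC(=O)N1I
Why: Electrophilic aromatic iodination goes para to the free phenol, whose two ortho positions are already occupied.

Step 11
Reactants: 15 2-hydroxy-5-iodo-3-methoxybenzaldehyde
Product: 16 5-iodo-3-methoxybenzene-1,2-diol
Conditions: 30 % H2O2, aq NaOH, THF, 0 °C to rt, N2; dilute HCl
Reagents that add atoms: hydrogen peroxide, OO
Why: Dakin oxidation converts the ortho-hydroxy aldehyde into the catechol by aryl migration to peroxide oxygen and loss of formate, the aryl iodide being inert.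

Step 12
Reactants: 16 5-iodo-3-methoxybenzene-1,2-diol
Product: 17 5-iodo-1-methoxy-2,3-bis(methoxymethoxy)benzene
Conditions: MOMCl (2.5 equiv), i-Pr2NEt, CH2Cl2, 0 °C to rt
Reagents that add atoms: chloromethyl methyl ether (MOMCl), COCCl
Why: Double Williamson-type O-alkylation protects the air-sensitive catechol with the same acetal used on ring A, so that one final operation frees all phenols.

Step 13
Reactants: 13 1,3-dioxoisoindolin-2-yl 2-[5-geranyl-4,6-bis(methoxymethoxy)-3-oxo-2,3-dihydro-1-benzofuran-2-yl]acetate; 17 5-iodo-1-methoxy-2,3-bis(methoxymethoxy)benzene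
Product: 21 (2S)-6-geranyl-2-[3-methoxy-4,5-bis(methoxymethoxy)phenyl]-5,7-bis(methoxymethoxy)chroman-4-one, via primary alkyl radical 18 (not isolated), via cyclopropyloxy radical 19 (not isolated), via chromanon-2-yl radical 20 (not isolated)
Conditions: NiBr2·diglyme (10 mol %), 4-heptyl-BiOX (12 mol %, the antipode that leads to (2S)-21), Zn dust (2 equiv), NaI (0.5 equiv), DMA, 5 °C; 13 added over 8 h by syringe pump
Reagents that add atoms: none
Why: Proposed new method: zerovalent nickel inserts into the C–I bond of 17, and single-electron reduction of 13 by low-valent nickel or Zn expels phthalimide anion and CO2 to leave primary radical 18. Radical 18 closes 3-exo-trig onto the adjacent ketone carbon to give cyclopropyloxy radical 19, whose β-scission at the bond shared by the two rings (old C2–C3 of the benzofuranone) transfers the aroyl carbon to the former side-chain CH2, so that the five-membered O-ring becomes the six-membered ring C in radical 20 (Dowd–Beckwith 1,2-acyl shift; ring C is never closed directly). Radical 20 is trapped by the chiral aryl complex of divalent nickel and the C2–C1′ bond forms by reductive elimination from trivalent nickel, the twofold-symmetric BiOX ligand deciding which face of the nearly planar chromanon-2-yl unit is arylated and so setting the only stereocentre. The closest known reaction types are the Dowd–Beckwith expansion of 2-(halomethyl)-3-oxo oxygen heterocycles, the nickel-catalysed decarboxylative cross-electrophile coupling of N-hydroxyphthalimide esters with aryl iodides, and the nickel-catalysed enantioselective arylation of cyclic α-oxy radicals; only their merger is new. The step needs the unimolecular acyl shift to outrun bimolecular capture of 18, which is secured by the 1,3-relation of radical carbon and C=O, by the gain on going from a primary to an O1-stabilised secondary radical with relief of five-ring strain, and by slow addition that keeps radical and aryl–nickel concentrations low. The geranyl alkenes lie too far from 18 and 20 for five- or six-membered cyclisation, and the absence of added base spares the acidic C2–H of 13, the MOM acetals and the product, which would open by retro-oxa-Michael reaction in base.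

Step 14
Reactants: 21 (2S)-6-geranyl-2-[3-methoxy-4,5-bis(methoxymethoxy)phenyl]-5,7-bis(methoxymethoxy)chroman-4-one
Product: 22 (2S)-2-(3,4-dihydroxy-5-methoxyphenyl)-6-geranyl-5,7-dihydroxychroman-4-one (target)
Conditions: 3 M aq HCl, MeOH, 45 °C
Reagents that add atoms: none
Why: Acid-catalysed acetal exchange with methanol removes all four MOM groups under conditions with close precedent for prenylated and geranylated flavanones, and C2 is not touched because acid does not trigger the retro-oxa-Michael path that racemises flavanones in base.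

**Compound list**
1 | phloroglucinol | Oc1cc(O)cc(O)c1 | starting material
2 | 3,5-bis(methoxymethoxy)phenol | COCOc1cc(O)cc(OCOC)c1 | intermediate
3 | [3,5-bis(methoxymethoxy)phenoxy]triisopropylsilane | COCOc1cc(O[Si](C(C)C)(C(C)C)C(C)C)cc(OCOC)c1 | intermediate
4 | geranyl bromide | BrC/C=C(\C)CCC=C(C)C | starting material
5 | 4-lithio derivative of 3 (aryllithium) | COCOc1cc(O[Si](C(C)C)(C(C)C)C(C)C)cc(OCOC)c1[Li] | intermediate
6 | [4-geranyl-3,5-bis(methoxymethoxy)phenoxy]triisopropylsilane | COCOc1cc(O[Si](C(C)C)(C(C)C)C(C)C)cc(OCOC)c1C/C=C(\C)CCC=C(C)C | intermediate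
7 | 4-geranyl-3,5-bis(methoxymethoxy)phenol | COCOc1cc(O)cc(OCOC)c1C/C=C(\C)CCC=C(C)C | intermediate
8 | 3-geranyl-6-hydroxy-2,4-bis(methoxymethoxy)benzaldehyde | O=Cc1c(O)cc(OCOC)c(C/C=C(\C)CCC=C(C)C)c1OCOC | intermediate
9 | methyl propiolate | C#CC(=O)OC | starting material
10 | methyl (E)-3-[2-formyl-4-geranyl-3,5-bis(methoxymethoxy)phenoxy]prop-2-enoate | COC(=O)/C=C/Oc1cc(OCOC)c(C/C=C(\C)CCC=C(C)C)c(OCOC)c1C=O | intermediate
11 | methyl 2-[5-geranyl-4,6-bis(methoxymethoxy)-3-oxo-2,3-dihydro-1-benzofuran-2-yl]acetate (racemic) | COC(=O)CC1Oc2cc(OCOC)c(C/C=C(\C)CCC=C(C)C)c(OCOC)c2C1=O | intermediate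
12 | 2-[5-geranyl-4,6-bis(methoxymethoxy)-3-oxo-2,3-dihydro-1-benzofuran-2-yl]acetic acid (racemic) | OC(=O)CC1Oc2cc(OCOC)c(C/C=C(\C)CCC=C(C)C)c(OCOC)c2C1=O | intermediate
13 | N-hydroxyphthalimide ester of 12 (racemic) | O=C(CC1Oc2cc(OCOC)c(C/C=C(\C)CCC=C(C)C)c(OCOC)c2C1=O)ON1C(=O)c2ccccc2C1=O | intermediate
14 | o-vanillin | COc1cccc(C=O)c1O | starting material
15 | 2-hydroxy-5-iodo-3-methoxybenzaldehyde | COc1cc(I)cc(C=O)c1O | intermediate
16 | 5-iodo-3-methoxybenzene-1,2-diol | COc1cc(I)cc(O)c1O | intermediate
17 | 5-iodo-1-methoxy-2,3-bis(methoxymethoxy)benzene | COCOc1cc(I)cc(OC)c1OCOC | intermediate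
18 | (3-oxo-2,3-dihydrobenzofuran-2-yl)methyl radical (primary alkyl radical) | [CH2]C1Oc2cc(OCOC)c(C/C=C(\C)CCC=C(C)C)c(OCOC)c2C1=O | intermediate
19 | cyclopropa[b]benzofuran-6b-yloxy radical (cyclopropyloxy radical) | [O]C12CC1Oc1cc(OCOC)c(C/C=C(\C)CCC=C(C)C)c(OCOC)c12 | intermediate
20 | 4-oxochroman-2-yl radical (chromanon-2-yl radical) | O=C1C[CH]Oc2cc(OCOC)c(C/C=C(\C)CCC=C(C)C)c(OCOC)c12 | intermediate
21 | (2S)-6-geranyl-2-[3-methoxy-4,5-bis(methoxymethoxy)phenyl]-5,7-bis(methoxymethoxy)chroman-4-one | COc1cc([C@@H]2CC(=O)c3c(cc(OCOC)c(C/C=C(\C)CCC=C(C)C)c3OCOC)O2)cc(OCOC)c1OCOC | intermediate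
22 | (2S)-2-(3,4-dihydroxy-5-methoxyphenyl)-6-geranyl-5,7-dihydroxychroman-4-one | COc1cc([C@@H]2CC(=O)c3c(cc(O)c(C/C=C(\C)CCC=C(C)C)c3O)O2)cc(O)c1O | target

Total step count: 14. Longest linear sequence: 11 steps (steps 1–9, 13, 14).

**Steps most likely to fail**

Step 13.
- What may go wrong: nickel may capture the primary radical before the acyl shift. The alkyl–nickel species may undergo β-hydride elimination. The aryloxy bond next to the radical may fragment. Zinc salts may promote enol-lactonisation of the active ester. Facial selectivity in the aryl transfer may be poor.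
- Fallback (known chemistry, ring expansion kept): it sets out from 13 and 17 and comes back at 21.
- Photoredox reductive decarboxylation of 13 (Ru(bpy)3(PF6)2, Hantzsch ester, blue light, CH2Cl2, high dilution) runs the same Dowd–Beckwith shift with hydrogen-atom termination and should give 6-geranyl-5,7-bis(methoxymethoxy)chroman-4-one F1.
- Soft enolisation (Me3SiOTf, Et3N, CH2Cl2, 0 °C) gives the trimethylsilyl enol ether F2, and Saegusa–Ito oxidation with Pd(OAc)2 in MeCN gives 6-geranyl-5,7-bis(methoxymethoxy)chromen-4-one F3.
- Iodide 17 is converted by iodine–magnesium exchange (i-PrMgCl·LiCl), B(OMe)3 and aqueous work-up into [3-methoxy-4,5-bis(methoxymethoxy)phenyl]boronic acid F4.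
- Palladium-catalysed asymmetric conjugate addition of F4 to F3 (Pd(OCOCF3)2, the t-BuPyOx antipode that gives S, NH4PF6, H2O, ClCH2CH2Cl, 60 °C), a reaction established for chromones, returns to 21.

Step 7.
- What may go wrong: the acyl anion equivalent may form slowly at the electron-rich, doubly ortho-substituted aldehyde, and the acrylate may be lost by retro-oxa-Michael reaction.
- Fallback: it sets out from 8 and comes back at 11.
- A Corey–Chaykovsky reaction (Me3S(O)I, NaH, DMSO), in which the phenoxide closes the ring, gives 5-geranyl-4,6-bis(methoxymethoxy)-2,3-dihydro-1-benzofuran-3-ol F5.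
- Dess–Martin periodinane with NaHCO3 gives 5-geranyl-4,6-bis(methoxymethoxy)-1-benzofuran-3(2H)-one F6.
- C-alkylation of its lithium enolate (LiN(SiMe3)2, THF, −78 °C) with methyl bromoacetate gives 11.

Step 14.
- What may go wrong: protons may induce cyclisation of the geranyl chain onto a freed neighbouring phenol or addition of methanol to the alkenes. Ring C may open under acid, with erosion of configuration.
- Fallback: it sets out from 21 and comes back at 22.
- Non-protic acetal-to-silyl-ether exchange (Me3SiOTf, 2,2′-bipyridyl, MeCN, 0 °C) gives the tetrakis(trimethylsilyl) ether F7.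
- F7 is hydrolysed with water at neutral pH to give 22.

**Further compounds**
F1 | step 13 | 6-geranyl-5,7-bis(methoxymethoxy)chroman-4-one | O=C1CCOc2cc(OCOC)c(C/C=C(\C)CCC=C(C)C)c(OCOC)c12
F2 | step 13 | 6-geranyl-5,7-bis(methoxymethoxy)-4-(trimethylsilyloxy)-2H-chromene | C[Si](C)(C)OC1=CCOc2cc(OCOC)c(C/C=C(\C)CCC=C(C)C)c(OCOC)c12
F3 | step 13 | 6-geranyl-5,7-bis(methoxymethoxy)chromen-4-one | O=c1ccoc2cc(OCOC)c(C/C=C(\C)CCC=C(C)C)c(OCOC)c12
F4 | step 13 | [3-methoxy-4,5-bis(methoxymethoxy)phenyl]boronic acid | COCOc1cc(B(O)O)cc(OC)c1OCOC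
F5 | step 7 | 5-geranyl-4,6-bis(methoxymethoxy)-2,3-dihydro-1-benzofuran-3-ol (racemic) | OC1COc2cc(OCOC)c(C/C=C(\C)CCC=C(C)C)c(OCOC)c12
F6 | step 7 | 5-geranyl-4,6-bis(methoxymethoxy)-1-benzofuran-3(2H)-one | O=C1COc2cc(OCOC)c(C/C=C(\C)CCC=C(C)C)c(OCOC)c12
F7 | step 14 | (2S)-6-geranyl-2-[3-methoxy-4,5-bis(trimethylsilyloxy)phenyl]-5,7-bis(trimethylsilyloxy)chroman-4-one | COc1cc([C@@H]2CC(=O)c3c(cc(O[Si](C)(C)C)c(C/C=C(\C)CCC=C(C)C)c3O[Si](C)(C)C)O2)cc(O[Si](C)(C)C)c1O[Si](C)(C)C
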